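**Retrosynthetic overview**

- Feature: in the oxolane of the target (O1, C2 with the trimethoxyphenyl group, C3 with CH2OH, C4 with the aroyl group, C5H2) the benzylic O1–C2 bond stands 1,3 to C4, the carbon alpha to the ketone that also holds C5. The ring O1–C2–C3–C4–C5 is therefore the ring-expanded form of an arylcyclopropane C2–C3–C4 with a formyl group (C5=O1) on C4.
- The cis pair C3–CH2OH / C4–C(=O)Ar is a cis-fused gamma-lactone in disguise, so the last disconnection is the ketone C–aryl bond: bicyclic lactone plus 3,4-dimethoxyphenyllithium.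
- The formyl cyclopropane lactone comes from an (E)-cinnamyl alpha-formyl diazoacetate by catalytic asymmetric intramolecular cyclopropanation. The diazo ester comes from trimethoxycinnamyl alcohol and bromoacetyl bromide, the formyl carbon from DMF.
- Ring order: lactone and cyclopropane close together (step 6), the cyclopropane is expanded to the 2,3-dihydrofuran (step 7), C4=C5 is saturated (step 8), and the lactone is opened (step 9).

Key step: step 7

Remark (assumption): the sense of induction of the amidoporphyrin cobalt catalyst on this substrate is not predicted here. Both antipodes of the ligand are accessible, and the one that delivers the (1S,5R,6S) cyclopropane 10 in a trial run is the one to be used. Target locants throughout are O1, C2 (aryl), C3 (CH2OH), C4 (aroyl), C5; in these the target is 2S,3R,4R.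

**Step 1**
Reactants: 1 (E)-3,4,5-trimethoxycinnamic acid
Product: 2 methyl (E)-3,4,5-trimethoxycinnamate
Conditions: MeOH, H2SO4 (cat.), reflux
Reagents that add atoms: methanol CO
Why: Fischer esterification driven by the excess of methanol, which leaves the E-alkene and the aryl ethers untouched.

**Step 2**
Reactants: 2 methyl (E)-3,4,5-trimethoxycinnamate
Product: 3 (E)-3-(3,4,5-trimethoxyphenyl)prop-2-en-1-ol
Conditions: DIBAL-H (iBu2AlH, 2.5 equiv), CH2Cl2, −78 to 0 °C; aq. KNa tartrate
Reagents that add atoms: none
Why: 1,2-reduction of a conjugated ester by DIBAL-H, which at low temperature should give the allylic alcohol without conjugate reduction and with the E-geometry kept.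

**Step 3**
Reactants: 3 (E)-3-(3,4,5-trimethoxyphenyl)prop-2-en-1-ol; 4 bromoacetyl bromide
Product: 5 (E)-3-(3,4,5-trimethoxyphenyl)prop-2-en-1-yl 2-bromoacetate
Conditions: NaHCO3 (3 equiv), MeCN, 0 °C
Reagents that add atoms: none
Why: O-acylation of a primary alcohol by an acid bromide, with solid bicarbonate taking up HBr so that the acid-sensitive electron-rich cinnamyl ester and the alpha-bromide both survive.

**Step 4**
Reactants: 5 (E)-3-(3,4,5-trimethoxyphenyl)prop-2-en-1-yl 2-bromoacetate
Product: 7 (E)-3-(3,4,5-trimethoxyphenyl)prop-2-en-1-yl 2-diazoacetate, via N-alkylated ditosylhydrazine 6 (not isolated)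
Conditions: TsNHNHTs (2 equiv), DBU (5 equiv), THF, 0 °C
Reagents that add atoms: N,N'-ditosylhydrazine Cc1ccc(cc1)S(=O)(=O)NNS(=O)(=O)c1ccc(C)cc1
Why: Fukuyama diazoacetate synthesis, in which the bromoacetate N-alkylates the ditosylhydrazine and DBU then expels two sulfinate ions in succession to leave the diazo group under conditions mild enough for the allylic ester.

**Step 5**
Reactants: 7 (E)-3-(3,4,5-trimethoxyphenyl)prop-2-en-1-yl 2-diazoacetate
Product: 9 (E)-3-(3,4,5-trimethoxyphenyl)prop-2-en-1-yl 2-diazo-3-oxopropanoate, via diazo iminium chloride 8 (not isolated)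
Conditions: DMF, (COCl)2, CHCl3, 0 to 40 °C; then 7, 2,6-di-tert-butylpyridine, 0 °C to rt; then 10% aq. AcOH, rt; NaHCO3 wash
Reagents that add atoms: N,N-dimethylformamide CN(C)C=O; water O
Why: Vilsmeier–Haack C-formylation, in which the diazo carbon of 7 (the most nucleophilic site of the molecule) attacks the chloroiminium salt and loses its proton to the hindered pyridine, which keeps HCl from destroying unreacted 7, and the acceptor-stabilised diazo iminium salt 8 is then hydrolysed by dilute acetic acid to the aldehyde with the diazo group intact.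

**Step 6**
Reactants: 9 (E)-3-(3,4,5-trimethoxyphenyl)prop-2-en-1-yl 2-diazo-3-oxopropanoate
Product: 10 (1S,5R,6S)-2-oxo-6-(3,4,5-trimethoxyphenyl)-3-oxabicyclo[3.1.0]hexane-1-carbaldehyde
Conditions: [Co(3,5-DitBu-ChenPhyrin)] (D2-symmetric chiral amidoporphyrin complex of divalent cobalt, 2 mol %), toluene, rt, N2 atmosphere
Reagents that add atoms: none
Why: Catalytic asymmetric intramolecular cyclopropanation by metalloradical catalysis, in which the cobalt carbene radical adds to the tethered alkene and the benzylic radical closes the three-membered ring; the chiral pocket of the ligand selects the alkene face and so sets C5 (the later C3), the lactone can only be cis-fused, and the E-geometry places the aryl group trans to the lactone CH2 and cis to the formyl group.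

**Step 7**
Reactants: 10 (1S,5R,6S)-2-oxo-6-(3,4,5-trimethoxyphenyl)-3-oxabicyclo[3.1.0]hexane-1-carbaldehyde
Product: 11 (3aR,4S)-4-(3,4,5-trimethoxyphenyl)-3a,4-dihydro-1H,3H-furo[3,4-c]furan-1-one
Conditions: Sc(OTf)3 (10 mol %), CH2Cl2, rt
Reagents that add atoms: none
Why: Sc(OTf)3 binds the 1,3-dicarbonyl unit of 10 and the strained C1–C6 bond, the only ring bond flanked by both acceptors and by the aryl donor, heterolyses to a 3,4,5-trimethoxybenzyl cation and a scandium-bound alpha-formyl lactone enolate, whose formyl oxygen turns toward the cation and forms O1–C2. The closest known reaction type is the Lewis-acid-catalysed Cloke–Wilson rearrangement of acceptor-substituted aryl cyclopropyl aldehydes and ketones to 2,3-dihydrofurans. The only ring closed is the five-membered oxacycle O1–C2–C3–C4=C5, by attack of the enolate oxygen on the trigonal benzylic cation (formally 5-exo-trig with the enol double bond inside the new ring, which oxygen can do through an in-plane lone pair), while the lactone ring stays closed throughout. C3 (C5 of 10) takes no part and keeps the configuration bought in step 6, and C2 is re-formed under substrate control, the planar cation closing with the aryl group trans to the C3–CH2O arm, the less crowded and more stable arrangement. The step needs this 2,3-trans selectivity and needs the formyl rather than the lactone oxygen to close; the first follows from the C3 substituent and the second from the fact that closure through the lactone carbonyl would demand a bridgehead double bond.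

**Step 8**
Reactants: 11 (3aR,4S)-4-(3,4,5-trimethoxyphenyl)-3a,4-dihydro-1H,3H-furo[3,4-c]furan-1-one
Product: 12 (3aR,4S,6aR)-4-(3,4,5-trimethoxyphenyl)tetrahydro-1H,3H-furo[3,4-c]furan-1-one (cis-fused)
Conditions: H2 (1 atm), 5% Rh/Al2O3, EtOAc, rt
Reagents that add atoms: none
Why: Heterogeneous syn-hydrogenation of the push–pull enol ether C4=C5, in which hydrogen should reach C4 on the face that carries C3–H because only that addition leads to the strain-free cis-fused bicyclic lactone (so the C3/C4 cis relation follows from C3), with Rh on Al2O3 in a neutral solvent chosen to spare the benzylic C2–O1 bond.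

**Step 9**
Reactants: 12 (3aR,4S,6aR)-4-(3,4,5-trimethoxyphenyl)tetrahydro-1H,3H-furo[3,4-c]furan-1-one; 13 4-bromo-1,2-dimethoxybenzene
Product: 16 Magnone B, via 3,4-dimethoxyphenyllithium 14 (not isolated), via lithium lactolate 15 (not isolated)
Conditions: 13, n-BuLi, THF, −78 °C; cannulated into 12, THF, −78 °C; AcOH/THF quench at −78 °C
Reagents that add atoms: none
Why: Bromine–lithium exchange followed by nucleophilic acyl addition to the lactone, in which the lithium lactolate 15 should not collapse at −78 °C so that a second addition is held back, and the cold acetic acid quench releases the gamma-hydroxy ketone without enolising C4, whose configuration (like those of C2 and C3) is carried over from 12.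

**Compound list**

1 | (E)-3,4,5-trimethoxycinnamic acid | COc1cc(/C=C/C(=O)O)cc(OC)c1OC | starting material
2 | methyl (E)-3,4,5-trimethoxycinnamate | COC(=O)/C=C/c1cc(OC)c(OC)c(OC)c1 | intermediate
3 | (E)-3-(3,4,5-trimethoxyphenyl)prop-2-en-1-ol | COc1cc(/C=C/CO)cc(OC)c1OC | intermediate
4 | bromoacetyl bromide | O=C(Br)CBr | starting material
5 | (E)-3-(3,4,5-trimethoxyphenyl)prop-2-en-1-yl 2-bromoacetate | BrCC(=O)OC/C=C/c1cc(OC)c(OC)c(OC)c1 | intermediate
6 | (E)-3-(3,4,5-trimethoxyphenyl)prop-2-en-1-yl 2-[1,2-bis(p-tolylsulfonyl)hydrazinyl]acetate | Cc1ccc(cc1)S(=O)(=O)NN(CC(=O)OC/C=C/c1cc(OC)c(OC)c(OC)c1)S(=O)(=O)c1ccc(C)cc1 | intermediate (not isolated)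
7 | (E)-3-(3,4,5-trimethoxyphenyl)prop-2-en-1-yl 2-diazoacetate | [N-]=[N+]=CC(=O)OC/C=C/c1cc(OC)c(OC)c(OC)c1 | intermediate
8 | diazo iminium chloride (dimethyliminium salt of the formyl diazoacetate) | [N-]=[N+]=C(C=[N+](C)C)C(=O)OC/C=C/c1cc(OC)c(OC)c(OC)c1.[Cl-] | intermediate (not isolated)
9 | (E)-3-(3,4,5-trimethoxyphenyl)prop-2-en-1-yl 2-diazo-3-oxopropanoate | O=CC(=[N+]=[N-])C(=O)OC/C=C/c1cc(OC)c(OC)c(OC)c1 | intermediate
10 | (1S,5R,6S)-2-oxo-6-(3,4,5-trimethoxyphenyl)-3-oxabicyclo[3.1.0]hexane-1-carbaldehyde | O=C[C@@]12C(=O)OC[C@@H]1[C@H]2c1cc(OC)c(OC)c(OC)c1 | intermediate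
11 | (3aR,4S)-4-(3,4,5-trimethoxyphenyl)-3a,4-dihydro-1H,3H-furo[3,4-c]furan-1-one | O=C1C2=CO[C@H](c3cc(OC)c(OC)c(OC)c3)[C@H]2CO1 | intermediate
12 | (3aR,4S,6aR)-4-(3,4,5-trimethoxyphenyl)tetrahydro-1H,3H-furo[3,4-c]furan-1-one | O=C1[C@H]2CO[C@H](c3cc(OC)c(OC)c(OC)c3)[C@H]2CO1 | intermediate
13 | 4-bromo-1,2-dimethoxybenzene | COc1ccc(Br)cc1OC | starting material
14 | 3,4-dimethoxyphenyllithium | [Li]c1ccc(OC)c(OC)c1 | intermediate (not isolated)
15 | lithium lactolate (tetrahedral adduct of 14 and 12, hemiketal carbon undefined) | [Li+].[O-]C1(c3ccc(OC)c(OC)c3)[C@H]2CO[C@H](c3cc(OC)c(OC)c(OC)c3)[C@H]2CO1 | intermediate (not isolated)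
16 | Magnone B, (3,4-dimethoxyphenyl)[(3R,4R,5S)-4-(hydroxymethyl)-5-(3,4,5-trimethoxyphenyl)oxolan-3-yl]methanone | COc1ccc(C(=O)[C@H]2CO[C@H](c3cc(OC)c(OC)c(OC)c3)[C@H]2CO)cc1OC | target

**Step count**

Total: 9 steps. Longest linear sequence: 9 steps (from 1); compounds 4 and 13 enter as bought fragments.

**Steps most likely to fail**

1. Step 7 (ring expansion). The benzylic cation may lose the C3 proton or oligomerise instead of closing, closure may give some of the 2,3-cis arrangement, or the aldehyde may degrade under the Lewis acid. The fallback sets out from 10 and comes back at 12. The aldehyde of 10 would be reduced chemoselectively (NaBH4, MeOH–THF, −40 °C) to (1S,5R,6S)-1-(hydroxymethyl)-6-(3,4,5-trimethoxyphenyl)-3-oxabicyclo[3.1.0]hexan-2-one F1. F1 would then be treated with catalytic TfOH in hexafluoroisopropanol, where protonation of the lactone carbonyl opens the C1–C6 bond and the primary hydroxyl captures the benzylic cation trans to the C3 arm. Tautomerisation of the lactone enol can only give the cis ring fusion, so 12 is reached directly. Here the ring oxygen arrives as an alcohol and not as a carbonyl oxygen, and the hydrogenation of step 8, with its own risk of benzylic C–O cleavage or arene reduction, is bypassed as well.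

2. Step 6 (asymmetric cyclopropanation). The formyl diazo ester may give insufficient facial discrimination or sluggish carbene transfer with the chosen cobalt porphyrin; the formylation of step 5 is an allied weak point. The fallback sets out from 7 and comes back at 10. Diazoacetate 7 would be cyclised with the chiral dirhodium carboxamidate Rh2(4R-MPPIM)4 or its antipode (CH2Cl2, reflux, slow addition), a catalyst class suited to trans-disubstituted allylic diazoacetates, to give (1S,5R,6R)-6-(3,4,5-trimethoxyphenyl)-3-oxabicyclo[3.1.0]hexan-2-one F2. The bridgehead alpha-proton of F2 would then be removed with LDA (THF, −78 °C) and the configurationally fixed cyclopropyl enolate formylated with N-methoxy-N-methylformamide to give 10. Step 5 is then not needed.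

3. Step 9 (aryllithium addition). Collapse of the lactolate before the quench would allow a second addition to the ketone, the aryllithium may enolise the lactone instead of adding, and base-mediated epimerisation at C4 of the product would erode the 3,4-cis relation. The fallback sets out from 12 and comes back at 16. Lactone 12 would be opened with Me(MeO)NH·HCl and Me3Al (CH2Cl2, 0 °C) to (3R,4R,5S)-4-(hydroxymethyl)-N-methoxy-N-methyl-5-(3,4,5-trimethoxyphenyl)oxolane-3-carboxamide F3. This would be silylated at once (TBSCl, imidazole, DMF) to (3R,4R,5S)-4-[(tert-butyldimethylsilyloxy)methyl]-N-methoxy-N-methyl-5-(3,4,5-trimethoxyphenyl)oxolane-3-carboxamide F4. Addition of 14 (THF, −78 °C) stops at the chelated adduct and on work-up should give [(3R,4R,5S)-4-[(tert-butyldimethylsilyloxy)methyl]-5-(3,4,5-trimethoxyphenyl)oxolan-3-yl](3,4-dimethoxyphenyl)methanone F5. Non-basic desilylation (HF·pyridine, THF, 0 °C) then gives 16.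

**Further compounds**

F1 | step 7 | (1S,5R,6S)-1-(hydroxymethyl)-6-(3,4,5-trimethoxyphenyl)-3-oxabicyclo[3.1.0]hexan-2-one | OC[C@@]12C(=O)OC[C@@H]1[C@H]2c1cc(OC)c(OC)c(OC)c1
F2 | step 6 | (1S,5R,6R)-6-(3,4,5-trimethoxyphenyl)-3-oxabicyclo[3.1.0]hexan-2-one | [C@@H]12C(=O)OC[C@@H]1[C@H]2c1cc(OC)c(OC)c(OC)c1
F3 | step 9 | (3R,4R,5S)-4-(hydroxymethyl)-N-methoxy-N-methyl-5-(3,4,5-trimethoxyphenyl)oxolane-3-carboxamide | CON(C)C(=O)[C@H]1CO[C@H](c2cc(OC)c(OC)c(OC)c2)[C@H]1CO
F4 | step 9 | (3R,4R,5S)-4-[(tert-butyldimethylsilyloxy)methyl]-N-methoxy-N-methyl-5-(3,4,5-trimethoxyphenyl)oxolane-3-carboxamide | CON(C)C(=O)[C@H]1CO[C@H](c2cc(OC)c(OC)c(OC)c2)[C@H]1CO[Si](C)(C)C(C)(C)C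
F5 | step 9 | [(3R,4R,5S)-4-[(tert-butyldimethylsilyloxy)methyl]-5-(3,4,5-trimethoxyphenyl)oxolan-3-yl](3,4-dimethoxyphenyl)methanone | COc1ccc(C(=O)[C@H]2CO[C@H](c3cc(OC)c(OC)c(OC)c3)[C@H]2CO[Si](C)(C)C(C)(C)C)cc1OC
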